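**Retrosynthetic overview**

1. The quinone ring is numbered C-1 (C=O next to the methyl-bearing carbon), C-2 (OH), C-3 (side chain), C-4 (C=O), C-5 (Cl), C-6 (CH3). The enabling feature is that C-3 lies between two oxygen-bearing ring carbons (C-2 and C-4), so the ring is a masked 2-alkylresorcinol mono-silyl ether whose only ring C–H (C-1) is para to the free hydroxyl.
2. Key disconnection (strain release): all six ring carbons come from siloxyalkyne 24 (C-2, C-3 and the whole side chain) and 4-chloro-3-methylcyclobut-2-enone 27 (C-4, C-5, C-6, C-1) by 4π opening, [2+2], 4π opening and 6π closure.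
3. Siloxyalkyne 24 comes from terminal alkyne 21, made by Nozaki–Hiyama–Kishi union of ring aldehyde 12 with (E)-vinyl iodide 17, then oxidation and CBS reduction for the (S)-carbinol.
4. The cyclohexanone ring (ring A) is made first: enamine Michael addition and aldol give (R)-4-methylcyclohexenone; anti conjugate allylation sets the quaternary carbon; axial enolate methylation sets the α-methyl group; the ketone travels as a dioxolane.
5. Order of ring formation: ring A (step 2), then the quinone ring (step 19, last ring of the skeleton); the four-membered ring of 27 (step 17) is only a transient four-carbon donor.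

Key step: step 19

Remark on the chemistry: the α-methyl group of the ketone is trans to the two other ring methyl groups, as drawn. It is treated as the kinetically formed, epimerisable centre, so it is set by enolate alkylation and kept under a ketal until the last step.

Abbreviations in names: Ket = (6S,7S,8R)-6,7,8-trimethyl-1,4-dioxaspiro[4.5]decan-7-yl; PSC = (2E,4S)-4-(tert-butyldimethylsilyloxy)-3-methyl-5-Ket-pent-2-en-1-yl.

**Route**

Step 1
Reactants: 1 propanal; 2 but-3-en-2-one
Product: 3 (R)-2-methyl-5-oxohexanal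
Conditions: (S)-α,α-diphenylprolinol methyl ether (5 mol %), ethyl 3,4-dihydroxybenzoate (20 mol %), neat, 4 °C
Reagents that add atoms: none
Why: Enamine-catalysed Michael addition; the diphenyl(methoxy)methyl group shields one face of the (E)-enamine, so the enone should be attacked from the open face and the methyl-bearing carbon set as R.

Step 2
Reactants: 3 (R)-2-methyl-5-oxohexanal
Product: 4 (R)-4-methylcyclohex-2-en-1-one
Conditions: KOH (0.1 M aq.), Bu4NOH (cat.), Et2O/THF, reflux
Reagents that add atoms: none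
Why: Intramolecular aldol condensation of the methyl ketone onto the aldehyde with dehydration; the stereocentre is not a reacting carbon and cyclisation should outrun enolisation of the aldehyde.

Step 3
Reactants: 4 (R)-4-methylcyclohex-2-en-1-one
Product: 5 trimethyl{[(3S,4R)-3,4-dimethylcyclohex-1-en-1-yl]oxy}silane
Conditions: MeMgBr, CuBr·SMe2 (5 mol %), TMSCl, DMPU, THF, −78 °C; Et3N quench
Reagents that add atoms: methylmagnesium bromide (C[Mg]Br); chlorotrimethylsilane (C[Si](C)(C)Cl)
Why: Copper-catalysed conjugate addition with in situ O-silylation gives a regiodefined silyl enol ether; methyl adds anti to the C-4 methyl group, and this new centre is erased in step 4.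

Step 4
Reactants: 5 trimethyl{[(3S,4R)-3,4-dimethylcyclohex-1-en-1-yl]oxy}silane
Product: 6 (R)-3,4-dimethylcyclohex-2-en-1-one
Conditions: Pd(OAc)2 (10 mol %), O2 (1 atm), DMSO, rt
Reagents that add atoms: none
Why: Saegusa–Ito oxidation; the palladium enolate can undergo β-hydride elimination only toward C-3, zerovalent palladium is reoxidised by O2, and the C-4 stereocentre is untouched.

Step 5
Reactants: 6 (R)-3,4-dimethylcyclohex-2-en-1-one
Product: 7 {[(3S,4R)-3,4-dimethyl-3-(prop-2-en-1-yl)cyclohex-1-en-1-yl]oxy}trimethylsilane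
Conditions: allylMgBr, CuBr·SMe2 (1.1 equiv), LiCl, TMSCl, THF, −78 °C
Reagents that add atoms: allylmagnesium bromide (C=CC[Mg]Br); chlorotrimethylsilane (C[Si](C)(C)Cl)
Why: Conjugate allylation with allylcopper and TMSCl; the allyl group adds axially, anti to the pseudoaxial C-4 methyl group, which should set the quaternary carbon with allyl trans to that methyl, and the enolate is trapped regiospecifically.

Step 6
Reactants: 7 {[(3S,4R)-3,4-dimethyl-3-(prop-2-en-1-yl)cyclohex-1-en-1-yl]oxy}trimethylsilane
Product: 9 (2S,3S,4R)-2,3,4-trimethyl-3-(prop-2-en-1-yl)cyclohexan-1-one, via lithium enolate 8 (not isolated)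
Conditions: MeLi, THF, 0 °C → rt; then MeI, DMPU, −78 → −40 °C
Reagents that add atoms: iodomethane (CI)
Why: Regiospecific lithium enolate from the silyl enol ether, then kinetic methylation; MeI should attack axially on the face anti to the axial quaternary methyl group (the other face would build a 1,3-diaxial methyl/methyl contact), placing the new methyl trans to both ring methyls and cis to allyl.

Step 7
Reactants: 9 (2S,3S,4R)-2,3,4-trimethyl-3-(prop-2-en-1-yl)cyclohexan-1-one
Product: 10 (6S,7S,8R)-6,7,8-trimethyl-7-(prop-2-en-1-yl)-1,4-dioxaspiro[4.5]decane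
Conditions: Me3SiOCH2CH2OSiMe3, TMSOTf (5 mol %), CH2Cl2, −78 → −20 °C; pyridine quench
Reagents that add atoms: 1,2-bis(trimethylsilyloxy)ethane (C[Si](C)(C)OCCO[Si](C)(C)C)
Why: Silyl-transfer ketalisation under kinetic, low-temperature conditions; it masks the ketone and locks the epimerisable α-centre against all later basic steps.

Step 8
Reactants: 10 (6S,7S,8R)-6,7,8-trimethyl-7-(prop-2-en-1-yl)-1,4-dioxaspiro[4.5]decane
Product: 12 2-Ket-acetaldehyde, via ozonide 11 (not isolated)
Conditions: O3, CH2Cl2, −78 °C; then PPh3, −78 °C → rt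
Reagents that add atoms: ozone (O=[O+][O-])
Why: Ozonolysis with reductive work-up; the terminal alkene is the only C=C and the ketal is inert.

Step 9
Reactants: 13 but-2-yn-1-ol
Product: 15 (E)-3-iodobut-2-en-1-ol, via alkenylzirconocene 14 (not isolated)
Conditions: Cp2Zr(H)Cl (2.2 equiv), THF, rt; then I2, 0 °C
Reagents that add atoms: iodine (II)
Why: Hydrozirconation is a syn addition that, after equilibration with excess reagent, places zirconium on the less hindered methyl-bearing carbon; iodinolysis with retention gives the (E)-iodide.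

Step 10
Reactants: 15 (E)-3-iodobut-2-en-1-ol
Product: 16 (E)-1-bromo-3-iodobut-2-ene
Conditions: CBr4, PPh3, CH2Cl2, 0 °C
Reagents that add atoms: carbon tetrabromide (BrC(Br)(Br)Br)
Why: Appel bromination of a primary allylic alcohol under neutral conditions; alkene geometry is kept.

Step 11
Reactants: 16 (E)-1-bromo-3-iodobut-2-ene
Product: 17 (E)-5-iodohex-4-en-1-yne
Conditions: HC≡CMgBr, CuBr·SMe2 (10 mol %), THF, 0 °C → rt
Reagents that add atoms: ethynylmagnesium bromide (C#C[Mg]Br)
Why: Copper-catalysed SN2 substitution of the primary allylic bromide gives the 1,4-enyne; the fully substituted γ-carbon disfavours SN2′ and the vinyl iodide is left intact.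

Step 12
Reactants: 12 2-Ket-acetaldehyde; 17 (E)-5-iodohex-4-en-1-yne
Product: 18 (3E)-3-methyl-1-Ket-hept-3-en-6-yn-2-ol (both C-2 epimers)
Conditions: CrCl2 (4 equiv), NiCl2 (1 mol %), DMSO, rt
Reagents that add atoms: none
Why: Nozaki–Hiyama–Kishi coupling; zerovalent nickel activates the alkenyl iodide, transmetalation gives an alkenylchromium that adds only to the aldehyde with retention of the E geometry; the carbinol centre is formed without control and is corrected in steps 13 and 14.

Step 13
Reactants: 18 (3E)-3-methyl-1-Ket-hept-3-en-6-yn-2-ol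
Product: 19 (3E)-3-methyl-1-Ket-hept-3-en-6-yn-2-one
Conditions: Dess–Martin periodinane, NaHCO3, CH2Cl2, 0 °C → rt
Reagents that add atoms: none
Why: Dess–Martin oxidation under buffered, near-neutral conditions converges both epimers to one enone without isomerising the skipped enyne.

Step 14
Reactants: 19 (3E)-3-methyl-1-Ket-hept-3-en-6-yn-2-one
Product: 20 (2S,3E)-3-methyl-1-Ket-hept-3-en-6-yn-2-ol
Conditions: (R)-2-methyl-CBS-oxazaborolidine (20 mol %), catecholborane, toluene, −78 °C; aq. NaOH work-up
Reagents that add atoms: none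
Why: Corey–Bakshi–Shibata reduction; with the α-methylalkenyl group as the large substituent and the CH2 group as the small one, the (R)-catalyst should deliver hydride to give the (S)-carbinol, and catecholborane at −78 °C leaves the terminal alkyne alone.

Step 15
Reactants: 20 (2S,3E)-3-methyl-1-Ket-hept-3-en-6-yn-2-ol
Product: 21 tert-butyl{[(2S,3E)-3-methyl-1-Ket-hept-3-en-6-yn-2-yl]oxy}dimethylsilane
Conditions: TBSOTf, 2,6-lutidine, CH2Cl2, −78 °C
Reagents that add atoms: tert-butyldimethylsilyl triflate (CC(C)(C)[Si](C)(C)OS(=O)(=O)C(F)(F)F)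
Why: Standard O-silylation; the free hydroxyl must be masked because it would add to the ketene in step 19.

Step 16
Reactants: 21 tert-butyl{[(2S,3E)-3-methyl-1-Ket-hept-3-en-6-yn-2-yl]oxy}dimethylsilane
Product: 24 (2S,3E)-2-(tert-butyldimethylsilyloxy)-3-methyl-1-Ket-7-(triisopropylsilyloxy)hept-3-en-6-yne, via lithium acetylide 22 (not isolated), via lithium ynolate 23 (not isolated)
Conditions: LiN(SiMe3)2, THF, −78 °C; t-BuOOLi (from t-BuOOH and LiN(SiMe3)2), −78 → 0 °C; i-Pr3SiOTf, −78 °C
Reagents that add atoms: lithium tert-butyl peroxide (CC(C)(C)OO[Li]); triisopropylsilyl triflate (CC(C)[Si](OS(=O)(=O)C(F)(F)F)(C(C)C)C(C)C)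
Why: Electrophilic oxygenation of the lithium acetylide by the lithium peroxide gives the ynolate, which the bulky silyl triflate traps on oxygen; the ketal and silyl ether survive and the base is too weak to deprotonate the allylic–propargylic CH2.

Step 17
Reactants: 25 propyne
Product: 26 4,4-dichloro-3-methylcyclobut-2-en-1-one
Conditions: Cl3CCOCl, Zn–Cu couple, Et2O/DME, rt (excess propyne)
Reagents that add atoms: trichloroacetyl chloride (ClC(Cl)(Cl)C(Cl)=O)
Why: [2+2] cycloaddition of dichloroketene, generated in situ, to the alkyne; the ketene carbonyl carbon bonds to the terminal alkyne carbon, placing methyl at C-3.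

Step 18
Reactants: 26 4,4-dichloro-3-methylcyclobut-2-en-1-one
Product: 27 4-chloro-3-methylcyclobut-2-en-1-one (racemic)
Conditions: Zn dust (1.1 equiv), AcOH, TMEDA, EtOH, 0 °C
Reagents that add atoms: none
Why: Zinc reduction of an α,α-dichloroketone removes the first chlorine faster than the second, so limiting zinc at 0 °C should stop at the monochloride; its stereocentre is irrelevant because it becomes sp2 in step 19.

Step 19
Reactants: 24 (2S,3E)-2-(tert-butyldimethylsilyloxy)-3-methyl-1-Ket-7-(triisopropylsilyloxy)hept-3-en-6-yne; 27 4-chloro-3-methylcyclobut-2-en-1-one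
Product: 32 2-chloro-3-methyl-6-PSC-5-(triisopropylsilyloxy)phenol, via chlorovinylketene 28 (not isolated), via vinylcyclobutenone 29 (not isolated), via dienylketene 30 (not isolated), via cyclohexadienone 31 (not isolated)
Conditions: toluene (0.2 M), 80 °C, then 110 °C; 27 (1.6 equiv) added in portions
Reagents that add atoms: none
Why: Release of four-ring strain drives the cascade: 27 opens by thermal 4π-electrocyclic ring opening to ketene 28, whose carbonyl carbon is attacked by the nucleophilic, chain-bearing carbon of the siloxyalkyne in a [2+2] cycloaddition to give 29, a second 4π opening gives 30, and enolisation of 31 gives the phenol. The closest known reaction type is the Danheiser benzannulation of cyclobutenones with siloxyalkynes to resorcinol mono-silyl ethers. The six-membered carbocycle is closed by thermal disrotatory 6π-electrocyclisation, which forms the bond between the ketene carbon and the chlorine-bearing diene terminus. No stereocentre is created, since the chlorine-bearing sp3 carbons of 27 and 31 end as sp2, and the four existing centres are remote and untouched under neutral thermal conditions. The step needs regioselectivity in the [2+2] event, which the oxygen-polarised alkyne secures: the side chain ends between the two oxygens, chlorine ortho to the new free hydroxyl and the single ring hydrogen para to it. It also needs chemoselectivity, secured because the substrate has no free OH and the ketone is masked, so the ketene meets only the ynol ether.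

Step 20
Reactants: 32 2-chloro-3-methyl-6-PSC-5-(triisopropylsilyloxy)phenol
Product: 33 2-chloro-3-methyl-6-PSC-5-(triisopropylsilyloxy)cyclohexa-2,5-diene-1,4-dione
Conditions: (KSO3)2NO (2.5 equiv), KH2PO4 (aq.), acetone, 0 °C → rt
Reagents that add atoms: potassium nitrosodisulfonate ([K+].[K+].[O]N(S(=O)(=O)[O-])S(=O)(=O)[O-])
Why: Teuber oxidation; the phenoxyl radical couples with a second nitroxyl radical at the only free ring carbon, which is para to the hydroxyl, giving the para-quinone; any silyl loss in the buffer is harmless because step 21 removes that group anyway.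

Step 21
Reactants: 33 2-chloro-3-methyl-6-PSC-5-(triisopropylsilyloxy)cyclohexa-2,5-diene-1,4-dione
Product: 34 2-chloro-5-hydroxy-6-[(2E,4S)-4-hydroxy-3-methyl-5-[(1S,2S,6R)-1,2,6-trimethyl-3-oxocyclohexyl]pent-2-en-1-yl]-3-methylcyclohexa-2,5-diene-1,4-dione (CNP0469571.2)
Conditions: HCl (1 M aq.), THF, 0 °C → rt
Reagents that add atoms: water (O)
Why: Mild acid hydrolysis of the dioxolane, the TBS ether and the vinylogous silyl ester; short exposure at or below room temperature should leave the kinetic α-methyl centre and the allylic alcohol intact.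

**Compound list**

1 | propanal | CCC=O | starting material
2 | but-3-en-2-one | C=CC(C)=O | starting material
3 | (R)-2-methyl-5-oxohexanal | O=C[C@H](C)CCC(C)=O | intermediate
4 | (R)-4-methylcyclohex-2-en-1-one | O=C1C=C[C@H](C)CC1 | intermediate
5 | trimethyl{[(3S,4R)-3,4-dimethylcyclohex-1-en-1-yl]oxy}silane | C[Si](C)(C)OC1=C[C@@H](C)[C@H](C)CC1 | intermediate
6 | (R)-3,4-dimethylcyclohex-2-en-1-one | O=C1C=C(C)[C@H](C)CC1 | intermediate
7 | {[(3S,4R)-3,4-dimethyl-3-(prop-2-en-1-yl)cyclohex-1-en-1-yl]oxy}trimethylsilane | C[Si](C)(C)OC1=C[C@@](C)(CC=C)[C@H](C)CC1 | intermediate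
8 | lithium (3S,4R)-3,4-dimethyl-3-(prop-2-en-1-yl)cyclohex-1-en-1-olate | [Li]OC1=C[C@@](C)(CC=C)[C@H](C)CC1 | intermediate
9 | (2S,3S,4R)-2,3,4-trimethyl-3-(prop-2-en-1-yl)cyclohexan-1-one | C=CC[C@@]1(C)[C@H](C)CCC(=O)[C@H]1C | intermediate
10 | (6S,7S,8R)-6,7,8-trimethyl-7-(prop-2-en-1-yl)-1,4-dioxaspiro[4.5]decane | C=CC[C@@]1(C)[C@H](C)CCC2(OCCO2)[C@H]1C | intermediate
11 | 3-(Ket-methyl)-1,2,4-trioxolane (ozonide, epimers at the trioxolane carbon) | C1(C[C@@]2(C)[C@H](C)CCC3(OCCO3)[C@H]2C)OOCO1 | intermediate
12 | 2-Ket-acetaldehyde | O=CC[C@@]1(C)[C@H](C)CCC2(OCCO2)[C@H]1C | intermediate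
13 | but-2-yn-1-ol | CC#CCO | starting material
14 | (E)-alkenylzirconocene chloride of but-2-yn-1-ol, O-zirconated | C/C(=C\CO[Zr](Cl)(C1C=CC=C1)C1C=CC=C1)[Zr](Cl)(C1C=CC=C1)C1C=CC=C1 | intermediate
15 | (E)-3-iodobut-2-en-1-ol | OC/C=C(\C)I | intermediate
16 | (E)-1-bromo-3-iodobut-2-ene | BrC/C=C(\C)I | intermediate
17 | (E)-5-iodohex-4-en-1-yne | C#CC/C=C(\C)I | intermediate
18 | (3E)-3-methyl-1-Ket-hept-3-en-6-yn-2-ol (both C-2 epimers) | C#CC/C=C(\C)C(O)C[C@@]1(C)[C@H](C)CCC2(OCCO2)[C@H]1C | intermediate
19 | (3E)-3-methyl-1-Ket-hept-3-en-6-yn-2-one | C#CC/C=C(\C)C(=O)C[C@@]1(C)[C@H](C)CCC2(OCCO2)[C@H]1C | intermediate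
20 | (2S,3E)-3-methyl-1-Ket-hept-3-en-6-yn-2-ol | C#CC/C=C(\C)[C@@H](O)C[C@@]1(C)[C@H](C)CCC2(OCCO2)[C@H]1C | intermediate
21 | tert-butyl{[(2S,3E)-3-methyl-1-Ket-hept-3-en-6-yn-2-yl]oxy}dimethylsilane | C#CC/C=C(\C)[C@@H](O[Si](C)(C)C(C)(C)C)C[C@@]1(C)[C@H](C)CCC2(OCCO2)[C@H]1C | intermediate
22 | lithium acetylide of 21 | [Li]C#CC/C=C(\C)[C@@H](O[Si](C)(C)C(C)(C)C)C[C@@]1(C)[C@H](C)CCC2(OCCO2)[C@H]1C | intermediate
23 | lithium ynolate from 22 | [Li]OC#CC/C=C(\C)[C@@H](O[Si](C)(C)C(C)(C)C)C[C@@]1(C)[C@H](C)CCC2(OCCO2)[C@H]1C | intermediate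
24 | (2S,3E)-2-(tert-butyldimethylsilyloxy)-3-methyl-1-Ket-7-(triisopropylsilyloxy)hept-3-en-6-yne | CC(C)[Si](C(C)C)(C(C)C)OC#CC/C=C(\C)[C@@H](O[Si](C)(C)C(C)(C)C)C[C@@]1(C)[C@H](C)CCC2(OCCO2)[C@H]1C | intermediate
25 | propyne | CC#C | starting material
26 | 4,4-dichloro-3-methylcyclobut-2-en-1-one | CC1=CC(=O)C1(Cl)Cl | intermediate
27 | 4-chloro-3-methylcyclobut-2-en-1-one (racemic) | CC1=CC(=O)C1Cl | intermediate
28 | (E)-4-chloro-3-methylbuta-1,3-dien-1-one | O=C=C/C(C)=C/Cl | intermediate
29 | 4-[(E)-1-chloroprop-1-en-2-yl]-2-PSC-3-(triisopropylsilyloxy)cyclobut-2-en-1-one (epimers at C-4) | O=C1C(C/C=C(\C)[C@@H](O[Si](C)(C)C(C)(C)C)C[C@@]2(C)[C@H](C)CCC3(OCCO3)[C@H]2C)=C(O[Si](C(C)C)(C(C)C)C(C)C)C1/C(C)=C/Cl | intermediate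
30 | (3E,5E)-6-chloro-5-methyl-2-PSC-3-(triisopropylsilyloxy)hexa-1,3,5-trien-1-one | O=C=C(C/C=C(\C)[C@@H](O[Si](C)(C)C(C)(C)C)C[C@@]1(C)[C@H](C)CCC2(OCCO2)[C@H]1C)/C(O[Si](C(C)C)(C(C)C)C(C)C)=C\C(C)=C\Cl | intermediate
31 | 6-chloro-5-methyl-2-PSC-3-(triisopropylsilyloxy)cyclohexa-2,4-dien-1-one (epimers at C-6) | O=C1C(Cl)C(C)=CC(O[Si](C(C)C)(C(C)C)C(C)C)=C1C/C=C(\C)[C@@H](O[Si](C)(C)C(C)(C)C)C[C@@]2(C)[C@H](C)CCC3(OCCO3)[C@H]2C | intermediate
32 | 2-chloro-3-methyl-6-PSC-5-(triisopropylsilyloxy)phenol | Oc1c(Cl)c(C)cc(O[Si](C(C)C)(C(C)C)C(C)C)c1C/C=C(\C)[C@@H](O[Si](C)(C)C(C)(C)C)C[C@@]2(C)[C@H](C)CCC3(OCCO3)[C@H]2C | intermediate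
33 | 2-chloro-3-methyl-6-PSC-5-(triisopropylsilyloxy)cyclohexa-2,5-diene-1,4-dione | CC1=C(Cl)C(=O)C(C/C=C(\C)[C@@H](O[Si](C)(C)C(C)(C)C)C[C@@]2(C)[C@H](C)CCC3(OCCO3)[C@H]2C)=C(O[Si](C(C)C)(C(C)C)C(C)C)C1=O | intermediate
34 | 2-chloro-5-hydroxy-6-[(2E,4S)-4-hydroxy-3-methyl-5-[(1S,2S,6R)-1,2,6-trimethyl-3-oxocyclohexyl]pent-2-en-1-yl]-3-methylcyclohexa-2,5-diene-1,4-dione | CC1=C(Cl)C(=O)C(C/C=C(\C)[C@@H](O)C[C@@]2(C)[C@H](C)CCC(=O)[C@H]2C)=C(O)C1=O | target

**Step count and risks**

Total step count: 21. Longest linear sequence: 16 steps (steps 1–8, 12–16, 19–21).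

Steps most likely to fail:

Step 19. The aldoketene 28 may dimerise before it meets the alkyne, the intermediate 29 may stall or decompose before its ring opening, and the product phenol may be O-acylated by excess ketene. The supply of 27 is itself fragile because step 18 can over-reduce. The fallback introduces chlorine after the ring is built and sets out from 24 and 26. Full dechlorination of 26 (excess Zn, AcOH, TMEDA, EtOH) gives 3-methylcyclobut-2-en-1-one F1, the best-precedented partner for siloxyalkynes. Heating F1 with 24 in toluene should give the chlorine-free phenol 3-methyl-2-PSC-5-(triisopropylsilyloxy)phenol F2. Bu4NF in THF at 0 °C cleaves the aryl silyl ether to 5-methyl-2-PSC-benzene-1,3-diol F3, whose two free ring positions are equivalent, so one equivalent of N-chlorosuccinimide should give a single monochloride, 4-chloro-5-methyl-2-PSC-benzene-1,3-diol F4. Teuber oxidation with (KSO3)2NO then attacks the remaining ring C–H, para to one hydroxyl, to give 2-chloro-5-hydroxy-3-methyl-6-PSC-cyclohexa-2,5-diene-1,4-dione F5, and aqueous HCl in THF removes the ketal and the TBS group, coming back to the route at 34.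

Step 6. Facial selectivity of the methylation may be eroded, and proton exchange between product and enolate may cause epimerisation or a second methylation. The fallback avoids an enolate altogether and sets out from 7. Simmons–Smith cyclopropanation (Et2Zn, CH2I2, CH2Cl2, 0 °C) of the electron-rich enol ether double bond, on the face anti to the axial quaternary methyl group, should give the siloxycyclopropane (1R,4R,5S,6S)-4,5-dimethyl-5-(prop-2-en-1-yl)-1-(trimethylsilyloxy)bicyclo[4.1.0]heptane F6, the terminal alkene being far less reactive. Acid-induced ring opening (aq. HCl, THF, 0 °C) cleaves the bond between the oxygen-bearing carbon and the cyclopropane CH2, which becomes the α-methyl group with its configuration fixed by the cyclopropanation, and the sequence comes back to the route at 9.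

Step 14. Enantioface discrimination may be insufficient because both carbonyl substituents are bulky, and the skipped enyne of 19 may isomerise into conjugation before it is reduced. The fallback sets out from 12 and 17 and replaces steps 12 to 14 by one catalytic asymmetric Nozaki–Hiyama–Kishi coupling (CrCl2 cat., NiCl2 cat., chiral oxazoline–sulfonamide ligand, Mn as stoichiometric reductant, Cp2ZrCl2, LiCl, MeCN). The carbinol centre is then set by the ligand during C–C bond formation, no enone is ever formed, and the sequence comes back to the route at 20.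

Further compounds

F1 | step 19 | 3-methylcyclobut-2-en-1-one | CC1=CC(=O)C1
F2 | step 19 | 3-methyl-2-PSC-5-(triisopropylsilyloxy)phenol | Oc1cc(C)cc(O[Si](C(C)C)(C(C)C)C(C)C)c1C/C=C(\C)[C@@H](O[Si](C)(C)C(C)(C)C)C[C@@]2(C)[C@H](C)CCC3(OCCO3)[C@H]2C
F3 | step 19 | 5-methyl-2-PSC-benzene-1,3-diol | Oc1cc(C)cc(O)c1C/C=C(\C)[C@@H](O[Si](C)(C)C(C)(C)C)C[C@@]2(C)[C@H](C)CCC3(OCCO3)[C@H]2C
F4 | step 19 | 4-chloro-5-methyl-2-PSC-benzene-1,3-diol | Oc1cc(C)c(Cl)c(O)c1C/C=C(\C)[C@@H](O[Si](C)(C)C(C)(C)C)C[C@@]2(C)[C@H](C)CCC3(OCCO3)[C@H]2C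
F5 | step 19 | 2-chloro-5-hydroxy-3-methyl-6-PSC-cyclohexa-2,5-diene-1,4-dione | CC1=C(Cl)C(=O)C(C/C=C(\C)[C@@H](O[Si](C)(C)C(C)(C)C)C[C@@]2(C)[C@H](C)CCC3(OCCO3)[C@H]2C)=C(O)C1=O
F6 | step 6 | (1R,4R,5S,6S)-4,5-dimethyl-5-(prop-2-en-1-yl)-1-(trimethylsilyloxy)bicyclo[4.1.0]heptane | C[Si](C)(C)O[C@@]12CC[C@@H](C)[C@](C)(CC=C)[C@@H]1C2
F0 | step 14 | none | none
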